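**Assumption:** the target is made as drawn, the open 3-oxo-1,10-diol (ring-chain tautomer of the 3,10-hemiketal); locants are germacrane locants (C1 CHOH, C3 C=O, C4 CHMe, C6 lactone O–CH, C7 ring fusion, C8 ester O–CH, C10 C(OH)Me, C11–C13 methylene lactone).

**Retrosynthetic overview**
1. C3 ketone ⇐ secondary nitro group (Nef); C8 isobutyrate ⇐ (8S)-alcohol by inversion; C1/C10 diol carried as an acetonide.
2. Ten-membered ring (formed last): C7–C8 by intramolecular indium Barbier reaction of a 3-(bromomethyl)butenolide, nucleophilic at its β-carbon C7, onto the C8 aldehyde.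
3. Lactone ring (formed first): C6–C7 by catalytic asymmetric 2-(alkoxycarbonyl)allylboration of the C6 aldehyde, then bromination/dehydrobromination.
4. Key bond C3–C4: the nitronate of a C1–C3/C8–C10 nitroalkane (acyl anion equivalent of the C3 ketone) adds to crotonaldehyde under iminium catalysis, setting C4 and freeing the C6 aldehyde.
5. Nitroalkane ⇐ 4-methylanisole: Birch reduction/ozonolysis fixes the (Z)-alkene; asymmetric dihydroxylation sets C1 and C10.

**Route**

Step 1
Reactants: 1 4-methylanisole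
Product: 2 1-methoxy-4-methylcyclohexa-1,4-diene
Conditions: Li, NH3 (l), t-BuOH, THF, −78 → −33 °C; NH4Cl
Reagents that add atoms: none
Why: Birch reduction of an anisole gives the 2,5-dihydro product with one enol ether and one methyl-substituted alkene held cis in the ring.

Step 2
Reactants: 2 1-methoxy-4-methylcyclohexa-1,4-diene
Product: 4 methyl (3Z)-6,6-dimethoxy-4-methylhex-3-enoate, via aldehyde ester 3 (not isolated)
Conditions: O3 (1 equiv), CH2Cl2/MeOH 4:1, −78 °C; Me2S, −78 °C → rt; then HC(OMe)3, p-TsOH (cat.), 0 °C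
Reagents that add atoms: ozone, [O-][O+]=O; trimethyl orthoformate, COC(OC)OC
Why: Criegee ozonolysis cleaves only the electron-rich enol ether (its carbon emerges as the methyl ester), the ring fixes the (Z)-trisubstituted alkene, and acetalisation masks the β,γ-unsaturated aldehyde before it can conjugate.

Step 3
Reactants: 4 methyl (3Z)-6,6-dimethoxy-4-methylhex-3-enoate
Product: 5 (3Z)-6,6-dimethoxy-4-methylhex-3-en-1-ol
Conditions: LiAlH4, THF, 0 °C
Reagents that add atoms: none
Why: Hydride reduction of the ester to the primary alcohol leaves the acetal and the isolated alkene untouched.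

Step 4
Reactants: 5 (3Z)-6,6-dimethoxy-4-methylhex-3-en-1-ol
Product: 6 (3Z)-6-iodo-1,1-dimethoxy-3-methylhex-3-ene
Conditions: I2, PPh3, imidazole, CH2Cl2, 0 °C → rt
Reagents that add atoms: iodine, II
Why: Appel iodination of the primary alcohol proceeds under buffered conditions that spare the acetal.

Step 5
Reactants: 6 (3Z)-6-iodo-1,1-dimethoxy-3-methylhex-3-ene
Product: 7 (3Z)-1,1-dimethoxy-3-methyl-6-nitrohex-3-ene
Conditions: NaNO2, phloroglucinol, DMF, rt
Reagents that add atoms: sodium nitrite, [Na+].[O-]N=O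
Why: Kornblum SN2 displacement of the primary iodide by nitrite at nitrogen gives the primary nitroalkane that later acts as the C3 acyl anion equivalent.

Step 6
Reactants: 7 (3Z)-1,1-dimethoxy-3-methyl-6-nitrohex-3-ene
Product: 8 (3R,4S)-1,1-dimethoxy-3-methyl-6-nitrohexane-3,4-diol
Conditions: K2OsO2(OH)4 (2 mol %), hydroquinine 1,4-phthalazinediyl diether ((DHQ)2PHAL, 5 mol %), N-methylmorpholine N-oxide, acetone/H2O 10:1, 0 °C, slow addition of 7
Reagents that add atoms: N-methylmorpholine N-oxide, C[N+]1([O-])CCOCC1; water, O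
Why: Sharpless asymmetric dihydroxylation with a neutral reoxidant (basic K3Fe(CN)6 would ionise and oxidise the nitro group) adds syn to the (Z)-alkene, which gives the C1/C10 relative configuration, and the dihydroquinine ligand selects the face giving (3R,4S), i.e. 10R,1S, with only moderate ee expected because the larger group sits in the less favourable quadrant.

Step 7
Reactants: 8 (3R,4S)-1,1-dimethoxy-3-methyl-6-nitrohexane-3,4-diol
Product: 9 (4S,5R)-5-(2,2-dimethoxyethyl)-2,2,5-trimethyl-4-(2-nitroethyl)-1,3-dioxolane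
Conditions: 2-methoxypropene, pyridinium p-toluenesulfonate (cat.), CH2Cl2, 0 °C
Reagents that add atoms: 2-methoxypropene, COC(C)=C
Why: Kinetic acetonide formation on the cis-diol is faster than ionisation of the dimethyl acetal, and the cis-dioxolane later pre-folds the chain for ring closure.

Step 8
Reactants: 9 (4S,5R)-5-(2,2-dimethoxyethyl)-2,2,5-trimethyl-4-(2-nitroethyl)-1,3-dioxolane; 10 (E)-but-2-enal
Product: 11 (3S)-5-[(4S,5R)-5-(2,2-dimethoxyethyl)-2,2,5-trimethyl-1,3-dioxolan-4-yl]-3-methyl-4-nitropentanal (both epimers at the nitro carbon)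
Conditions: (R)-2-[diphenyl(trimethylsilyloxy)methyl]pyrrolidine (15 mol %), LiOAc (15 mol %), 10 (3 equiv), CH2Cl2/MeOH 9:1, rt
Reagents that add atoms: none
Why: Iminium-catalysed (Hayashi–Jørgensen) Michael addition in which the nitronate of 9, an acyl anion equivalent for the C3 ketone, attacks the β-carbon of crotonaldehyde on the face left open by the (R)-catalyst, setting C4 as S and releasing the C6 aldehyde, while the nitro-bearing carbon forms as a mixture that is erased in step 14.

Step 9
Reactants: 11 the nitro aldehyde of step 8; 12 ethyl 2-[(4,4,5,5-tetramethyl-1,3,2-dioxaborolan-2-yl)methyl]prop-2-enoate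
Product: 14 (5R)-5-{(2S)-4-[(4S,5R)-5-(2,2-dimethoxyethyl)-2,2,5-trimethyl-1,3-dioxolan-4-yl]-2-methyl-3-nitrobutyl}-3-methylideneoxolan-2-one, via homoallylic borate 13 (not isolated)
Conditions: (S)-3,3′-bis(2,4,6-triisopropylphenyl)-1,1′-binaphthyl-2,2′-diyl hydrogen phosphate ((S)-TRIP, 5 mol %), 4 Å MS, toluene, −30 °C → rt; then 50 °C
Reagents that add atoms: none
Why: Chiral phosphoric acid-catalysed allylboration through a chair transition state delivers the allyl group to the Si face of the aldehyde (6R, by analogy with the parent allylboration), and the borate then lactonises with loss of the ethoxyborane.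

Step 10
Reactants: 14 the α-methylene lactone of step 9
Product: 16 (5R)-3-(bromomethyl)-5-{(2S)-4-[(4S,5R)-5-(2,2-dimethoxyethyl)-2,2,5-trimethyl-1,3-dioxolan-4-yl]-2-methyl-3-nitrobutyl}furan-2(5H)-one, via dibromo lactone 15 (not isolated)
Conditions: Br2 (1.05 equiv), K2CO3 (s), CH2Cl2, 0 °C, dark; then Et3N, 0 °C → rt
Reagents that add atoms: bromine, BrBr
Why: Bromine adds to the only alkene present and E2 loss of HBr towards C7 moves the double bond into the ring, leaving the allylic bromide (addition–elimination, as used to make 3-(bromomethyl)furan-2(5H)-one from the parent methylene lactone).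

Step 11
Reactants: 16 the bromomethyl butenolide of step 10
Product: 17 2-{(4R,5S)-5-[(3S)-4-[(2R)-4-(bromomethyl)-5-oxo-2,5-dihydrofuran-2-yl]-3-methyl-2-nitrobutyl]-2,2,4-trimethyl-1,3-dioxolan-4-yl}acetaldehyde
Conditions: pyridinium p-toluenesulfonate (cat.), acetone/H2O 20:1, rt
Reagents that add atoms: water, O
Why: Acid-catalysed transacetalisation in wet acetone cleaves the acyclic dimethyl acetal while the acetone solvent keeps the acetonide in place.

Step 12
Reactants: 17 the bromo aldehyde of step 11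
Product: 18 (1S,4S,6R,7R,8S,10R)-8-hydroxy-1,10-(isopropylidenedioxy)-3-nitrogermacr-11(13)-en-6,12-olide (C3 epimers)
Conditions: In powder (3 equiv), NaI (1 equiv), DMF, 25 °C, syringe-pump addition of 17 over 12 h (final 2 mM); aq NH4Cl
Reagents that add atoms: none
Why: Proposed new method: an intramolecular indium Barbier reaction closing the ten-membered ring, in which the allylindium from the ring-locked (E)-allylic bromide is nucleophilic at the butenolide β-carbon C7 and adds to the C8 aldehyde through a chair Zimmerman–Traxler transition state anti to the C6 substituent (trans-lactone, 7,8-anti, hence 8S), with the cis-acetonide folding the chain and the nitro group masking the C3 ketone from attack; the closest known chemistry is the intermolecular zinc or indium Barbier reaction of 3-(bromomethyl)furan-2(5H)-ones with aldehydes and the CrCl2-mediated macrocyclic allylations used for germacranolides.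

Step 13
Reactants: 18 the (8S)-alcohol of step 12; 19 2-methylpropanoic acid
Product: 20 (1S,4S,6R,7S,8R,10R)-1,10-(isopropylidenedioxy)-8-(2-methylpropanoyloxy)-3-nitrogermacr-11(13)-en-6,12-olide (C3 epimers)
Conditions: PPh3, diisopropyl azodicarboxylate, 19 (3 equiv), toluene, 0 °C → rt
Reagents that add atoms: none
Why: Mitsunobu esterification: SN2 displacement of the C8 oxyphosphonium by isobutyrate inverts C8 to R and installs the ester in one operation, the acetonide keeping the other hydroxyls out of play.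

Step 14
Reactants: 20 the nitro ester of step 13
Product: 22 (1S,4S,6R,7S,8R,10R)-1,10-dihydroxy-8-(2-methylpropanoyloxy)-3-oxogermacr-11(13)-en-6,12-olide (CNP0180091.1), via ketone acetonide 21 (not isolated)
Conditions: NaNO2, AcOH, DMSO, 35 °C; then AcOH/H2O 4:1, 45 °C
Reagents that add atoms: water, O
Why: Nitrite-mediated Nef reaction (nitrosation of the aci-nitro form, then hydrolysis) unveils the C3 ketone from both nitro epimers under weakly acidic conditions that should not epimerise C4 or touch the methylene lactone, and warm aqueous acetic acid then hydrolyses the acetonide.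

**Compound list**
1 | 4-methylanisole | COc1ccc(C)cc1 | starting material
2 | 1-methoxy-4-methylcyclohexa-1,4-diene | COC1=CCC(C)=CC1 | intermediate
3 | methyl (3Z)-4-methyl-6-oxohex-3-enoate (formed in the flask) | COC(=O)C/C=C(/C)CC=O | intermediate
4 | methyl (3Z)-6,6-dimethoxy-4-methylhex-3-enoate | COC(=O)C/C=C(/C)CC(OC)OC | intermediate
5 | (3Z)-6,6-dimethoxy-4-methylhex-3-en-1-ol | OCC/C=C(/C)CC(OC)OC | intermediate
6 | (3Z)-6-iodo-1,1-dimethoxy-3-methylhex-3-ene | ICC/C=C(/C)CC(OC)OC | intermediate
7 | (3Z)-1,1-dimethoxy-3-methyl-6-nitrohex-3-ene | [O-][N+](=O)CC/C=C(/C)CC(OC)OC | intermediate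
8 | (3R,4S)-1,1-dimethoxy-3-methyl-6-nitrohexane-3,4-diol | COC(OC)C[C@@](C)(O)[C@@H](O)CC[N+](=O)[O-] | intermediate
9 | (4S,5R)-5-(2,2-dimethoxyethyl)-2,2,5-trimethyl-4-(2-nitroethyl)-1,3-dioxolane | COC(OC)C[C@@]1(C)OC(C)(C)O[C@H]1CC[N+](=O)[O-] | intermediate
10 | (E)-but-2-enal (crotonaldehyde) | C/C=C/C=O | starting material
11 | (3S)-5-[(4S,5R)-5-(2,2-dimethoxyethyl)-2,2,5-trimethyl-1,3-dioxolan-4-yl]-3-methyl-4-nitropentanal (nitro epimers) | O=CC[C@H](C)C([N+](=O)[O-])C[C@@H]1OC(C)(C)O[C@]1(C)CC(OC)OC | intermediate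
12 | ethyl 2-[(4,4,5,5-tetramethyl-1,3,2-dioxaborolan-2-yl)methyl]prop-2-enoate | CCOC(=O)C(=C)CB1OC(C)(C)C(C)(C)O1 | starting material
13 | pinacol borate of the (6R)-homoallylic alcohol, ethyl ester (formed in the flask) | CCOC(=O)C(=C)C[C@H](OB1OC(C)(C)C(C)(C)O1)C[C@H](C)C([N+](=O)[O-])C[C@@H]2OC(C)(C)O[C@]2(C)CC(OC)OC | intermediate
14 | (5R)-5-{(2S)-4-[(4S,5R)-5-(2,2-dimethoxyethyl)-2,2,5-trimethyl-1,3-dioxolan-4-yl]-2-methyl-3-nitrobutyl}-3-methylideneoxolan-2-one | C=C1C[C@H](OC1=O)C[C@H](C)C([N+](=O)[O-])C[C@@H]2OC(C)(C)O[C@]2(C)CC(OC)OC | intermediate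
15 | 3-bromo-3-(bromomethyl) analogue of 14 (formed in the flask) | BrCC1(Br)C[C@H](OC1=O)C[C@H](C)C([N+](=O)[O-])C[C@@H]2OC(C)(C)O[C@]2(C)CC(OC)OC | intermediate
16 | (5R)-3-(bromomethyl)-5-{(2S)-4-[(4S,5R)-5-(2,2-dimethoxyethyl)-2,2,5-trimethyl-1,3-dioxolan-4-yl]-2-methyl-3-nitrobutyl}furan-2(5H)-one | BrCC1=C[C@H](OC1=O)C[C@H](C)C([N+](=O)[O-])C[C@@H]2OC(C)(C)O[C@]2(C)CC(OC)OC | intermediate
17 | 2-{(4R,5S)-5-[(3S)-4-[(2R)-4-(bromomethyl)-5-oxo-2,5-dihydrofuran-2-yl]-3-methyl-2-nitrobutyl]-2,2,4-trimethyl-1,3-dioxolan-4-yl}acetaldehyde | BrCC1=C[C@H](OC1=O)C[C@H](C)C([N+](=O)[O-])C[C@@H]2OC(C)(C)O[C@]2(C)CC=O | intermediate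
18 | (1S,4S,6R,7R,8S,10R)-8-hydroxy-1,10-(isopropylidenedioxy)-3-nitrogermacr-11(13)-en-6,12-olide (C3 epimers) | C=C1C(=O)O[C@@H]2C[C@H](C)C([N+](=O)[O-])C[C@@H]3OC(C)(C)O[C@]3(C)C[C@H](O)[C@@H]12 | intermediate
19 | 2-methylpropanoic acid (isobutyric acid) | CC(C)C(O)=O | starting material
20 | (1S,4S,6R,7S,8R,10R)-1,10-(isopropylidenedioxy)-8-(2-methylpropanoyloxy)-3-nitrogermacr-11(13)-en-6,12-olide (C3 epimers) | C=C1C(=O)O[C@@H]2C[C@H](C)C([N+](=O)[O-])C[C@@H]3OC(C)(C)O[C@]3(C)C[C@@H](OC(=O)C(C)C)[C@@H]12 | intermediate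
21 | (1S,4S,6R,7S,8R,10R)-1,10-(isopropylidenedioxy)-8-(2-methylpropanoyloxy)-3-oxogermacr-11(13)-en-6,12-olide (formed in the flask) | C=C1C(=O)O[C@@H]2C[C@H](C)C(=O)C[C@@H]3OC(C)(C)O[C@]3(C)C[C@@H](OC(=O)C(C)C)[C@@H]12 | intermediate
22 | (1S,4S,6R,7S,8R,10R)-1,10-dihydroxy-8-(2-methylpropanoyloxy)-3-oxogermacr-11(13)-en-6,12-olide | C=C1C(=O)O[C@@H]2C[C@H](C)C(=O)C[C@H](O)[C@](C)(O)C[C@@H](OC(=O)C(C)C)[C@@H]12 | target

**Total step count:** 14. **Longest linear sequence:** 14 steps (1 → 22); 10, 12 and 19 are bought.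

**Three steps most likely to fail**

Step 12 (ring closure). Oligomerisation, protonolysis of the allylindium, or a cis ring fusion are all possible, and the C8 configuration is predicted only by analogy with intermolecular cases. The fallback sets out from 16 and comes back at 20. Compound 16 is treated with hexabutylditin and Pd2(dba)3/PPh3 (a zerovalent palladium catalyst) to give the allylic stannane F1. Transacetalisation as in step 11 gives the stannyl aldehyde F2. BF3·OEt2 in CH2Cl2 at −78 °C under high dilution then closes the ring through an open, antiperiplanar transition state, which for the ring-locked allyl unit is 7,8-syn and gives the (8R)-alcohol F3 directly. Acylation with isobutyric anhydride, DMAP and pyridine gives 20, so that step 13 is not needed on this branch.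

Step 13 (Mitsunobu inversion). The C8 alcohol is hindered, and elimination towards the C7–C11 diene can compete. The fallback sets out from 18 and comes back at 20, separating activation from displacement. Triflic anhydride and pyridine in CH2Cl2 at −30 °C give the C8 triflate F4. Caesium isobutyrate with 18-crown-6 in toluene at rt then displaces it by SN2 with inversion to give 20.

Step 14 (Nef reaction and deprotection). The nitrosative Nef may be slow on the hindered secondary nitro group or may scramble C4. The fallback sets out from 20 and comes back at 22, using a reductive Nef on the unprotected diol. Aqueous acetic acid at 45 °C first removes the acetonide to give the nitro diol F5. Aqueous TiCl3 in THF at rt then reduces the nitro group through the oxime to the imine, whose hydrolysis gives 22; the free C10 hydroxyl can hold the new ketone as its hemiketal and so limits enolisation towards C4.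

**Further compounds**
F1 | step 12 | (5R)-3-[(tributylstannyl)methyl] analogue of 16 (allylic stannane, dimethyl acetal) | CCCC[Sn](CCCC)(CCCC)CC1=C[C@H](OC1=O)C[C@H](C)C([N+](=O)[O-])C[C@@H]2OC(C)(C)O[C@]2(C)CC(OC)OC
F2 | step 12 | (5R)-3-[(tributylstannyl)methyl] analogue of 17 (allylic stannane, C8 aldehyde) | CCCC[Sn](CCCC)(CCCC)CC1=C[C@H](OC1=O)C[C@H](C)C([N+](=O)[O-])C[C@@H]2OC(C)(C)O[C@]2(C)CC=O
F3 | step 12 | (1S,4S,6R,7R,8R,10R)-8-hydroxy-1,10-(isopropylidenedioxy)-3-nitrogermacr-11(13)-en-6,12-olide (C3 epimers) | C=C1C(=O)O[C@@H]2C[C@H](C)C([N+](=O)[O-])C[C@@H]3OC(C)(C)O[C@]3(C)C[C@@H](O)[C@@H]12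
F4 | step 13 | C8 trifluoromethanesulfonate of 18 | C=C1C(=O)O[C@@H]2C[C@H](C)C([N+](=O)[O-])C[C@@H]3OC(C)(C)O[C@]3(C)C[C@H](OS(=O)(=O)C(F)(F)F)[C@@H]12
F5 | step 14 | (1S,4S,6R,7S,8R,10R)-1,10-dihydroxy-8-(2-methylpropanoyloxy)-3-nitrogermacr-11(13)-en-6,12-olide (C3 epimers) | C=C1C(=O)O[C@@H]2C[C@H](C)C([N+](=O)[O-])C[C@H](O)[C@](C)(O)C[C@@H](OC(=O)C(C)C)[C@@H]12
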